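**Strategy.** Ring A is disconnected rather than substituted. It is a 2-alkyl-5-methoxyresorcinol whose C3', the carbon holding the stereocentre C3, sits between the oxygenated C2' and C4' and para to the C6' methoxy group. Exactly this pattern arises when a siloxyalkyne meets the vinylketene from 3-methoxycyclobutenone. One thermal operation therefore forges C2'–C3' and C4'–C5', closes ring A at C1'–C2' and leaves the finished C3 and C5 stereocentres untouched. The precursor is a triisopropylsiloxyalkyne whose propargylic carbon is C3 (R), carrying the (E)-4-(methoxymethoxy)styryl arm and the silyl-protected C5 carbinol chain; the cinnamoyl group is added afterwards to the symmetric ring.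

Key step: step 14

Remark (numbering): heptanoid chain C1–C7 from the 4-hydroxyphenyl end (C3 benzylic methine, C5 carbinol); ring A has C1' cinnamoyl, C2'/C4' OH, C3' alkyl, C6' OMe. The target is (3R,5S). R* = (1E,3R,5S)-5-[(tert-butyldimethylsilyl)oxy]-1-[4-(methoxymethoxy)phenyl]-7-phenylhept-1-en-3-yl.

Remark (assumption): N-methoxy-N-methylcinnamamide 29 is taken as a purchased compound, and in step 7 the antipode of the carbene ligand that gives (3R)-10 is used, the sense of induction being assigned by analogy.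

**Route**

Step 1
Reactants: 1 ethyl 3-oxo-5-phenylpentanoate
Product: 2 ethyl (3S)-3-hydroxy-5-phenylpentanoate
Conditions: H2 (50 atm), RuCl2[(S)-BINAP] (0.5 mol%), EtOH, 50 °C
Reagents that add atoms: none
Why: Noyori asymmetric hydrogenation of a β-keto ester, in which the ketone chelates the (S)-BINAP–ruthenium centre through the ester carbonyl and hydride is delivered to the face that gives the (3S)-alcohol, the future C5 (S).

Step 2
Reactants: 2 ethyl (3S)-3-hydroxy-5-phenylpentanoate
Product: 3 ethyl (3S)-3-[(tert-butyldimethylsilyl)oxy]-5-phenylpentanoate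
Conditions: TBSCl, imidazole, DMF, rt
Reagents that add atoms: tert-butyldimethylsilyl chloride, CC(C)(C)[Si](C)(C)Cl
Why: Imidazole-promoted silylation of a secondary alcohol gives a silyl ether that should survive the basic, organometallic and thermal steps and fall to the final acid.

Step 3
Reactants: 3 ethyl (3S)-3-[(tert-butyldimethylsilyl)oxy]-5-phenylpentanoate
Product: 4 (3S)-3-[(tert-butyldimethylsilyl)oxy]-5-phenylpentanal
Conditions: i-Bu2AlH (1.1 equiv), CH2Cl2, −78 °C; aq. potassium sodium tartrate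
Reagents that add atoms: none
Why: Partial reduction of an ester by i-Bu2AlH at −78 °C stops at the aluminium hemiacetal, which releases the aldehyde (future C3) only on work-up.

Step 4
Reactants: 4 (3S)-3-[(tert-butyldimethylsilyl)oxy]-5-phenylpentanal
Product: 5 ethyl (2E,5S)-5-[(tert-butyldimethylsilyl)oxy]-7-phenylhept-2-enoate
Conditions: (EtO)2P(O)CH2CO2Et, LiCl, DBU, MeCN, 0 °C → rt
Reagents that add atoms: triethyl phosphonoacetate, CCOC(=O)CP(=O)(OCC)OCC
Why: Horner–Wadsworth–Emmons olefination under mild LiCl/amine (Masamune–Roush) conditions should give the (E)-enoate without β-elimination of the silyloxy group.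

Step 5
Reactants: 5 ethyl (2E,5S)-5-[(tert-butyldimethylsilyl)oxy]-7-phenylhept-2-enoate
Product: 6 (2E,5S)-5-[(tert-butyldimethylsilyl)oxy]-7-phenylhept-2-en-1-ol
Conditions: i-Bu2AlH (2.5 equiv), CH2Cl2, −78 → 0 °C; aq. potassium sodium tartrate
Reagents that add atoms: none
Why: 1,2-Reduction of an α,β-unsaturated ester by i-Bu2AlH gives the allylic alcohol with the (E)-geometry retained.

Step 6
Reactants: 6 (2E,5S)-5-[(tert-butyldimethylsilyl)oxy]-7-phenylhept-2-en-1-ol
Product: 7 diethyl (2E,5S)-5-[(tert-butyldimethylsilyl)oxy]-7-phenylhept-2-en-1-yl phosphate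
Conditions: (EtO)2P(O)Cl, pyridine, DMAP (cat.), CH2Cl2, 0 °C → rt
Reagents that add atoms: diethyl chlorophosphate, CCOP(=O)(Cl)OCC
Why: Phosphorylation of a primary allylic alcohol under nucleophilic catalysis installs the leaving group needed for copper-catalysed SN2' substitution.

Step 7
Reactants: 7 diethyl (2E,5S)-5-[(tert-butyldimethylsilyl)oxy]-7-phenylhept-2-en-1-yl phosphate, 8 ethynyltrimethylsilane
Product: 10 (3R,5S)-5-[(tert-butyldimethylsilyl)oxy]-7-phenyl-3-[(trimethylsilyl)ethynyl]hept-1-ene, via alkynylalane 9 (not isolated)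
Conditions: 8, i-Bu2AlH, Et3N (5 mol%), hexanes, rt; then 7, CuCl2·2H2O (5 mol%), enantiopure 4,5-diphenylimidazolinium salt bearing N-(2-sulfonatophenyl) and N-(2,6-diisopropylphenyl) groups (carbene precursor, 5.5 mol%), THF, −30 °C
Reagents that add atoms: none
Why: Copper-catalysed enantioselective allylic substitution (SN2', γ-selective) of an (E)-allylic phosphate by an alkynylaluminium reagent, in which the chiral carbene–copper alkynyl adds to C3 on the alkene face dictated by the ligand (catalyst control, C5 being a remote spectator), so that C3 (R) is created with vinyl and alkynyl groups in place and any C3 epimer is a separable diastereomer.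

Step 8
Reactants: 11 4-hydroxybenzaldehyde
Product: 12 4-(methoxymethoxy)benzaldehyde
Conditions: MOMCl, i-Pr2NEt, CH2Cl2, 0 °C → rt
Reagents that add atoms: chloromethyl methyl ether, COCCl
Why: O-Alkylation of a phenol with chloromethyl methyl ether gives an acetal that is stable to bases and organometallic reagents.

Step 9
Reactants: 12 4-(methoxymethoxy)benzaldehyde
Product: 13 1-ethenyl-4-(methoxymethoxy)benzene
Conditions: Ph3PCH3Br, KOt-Bu, THF, 0 °C → rt
Reagents that add atoms: methyltriphenylphosphonium bromide, C[P+](c1ccccc1)(c1ccccc1)c1ccccc1.[Br-]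
Why: Wittig methylenation of an aromatic aldehyde with the non-stabilised ylide gives the styrene.

Step 10
Reactants: 10 (3R,5S)-5-[(tert-butyldimethylsilyl)oxy]-7-phenyl-3-[(trimethylsilyl)ethynyl]hept-1-ene, 13 1-ethenyl-4-(methoxymethoxy)benzene
Product: 14 (1E,3R,5S)-5-[(tert-butyldimethylsilyl)oxy]-1-[4-(methoxymethoxy)phenyl]-7-phenyl-3-[(trimethylsilyl)ethynyl]hept-1-ene
Conditions: 13 (3 equiv), second-generation Hoveyda–Grubbs catalyst [RuCl2(H2IMes)(=CH-C6H4-2-Oi-Pr)] (5 mol%), CH2Cl2, 40 °C
Reagents that add atoms: none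
Why: Ruthenium-catalysed olefin cross-metathesis of a branched terminal alkene with excess styrene, driven by loss of ethene, should give the conjugated (E)-styrene while the silyl cap keeps the alkyne out of enyne metathesis and C3 is not touched.

Step 11
Reactants: 14 (1E,3R,5S)-5-[(tert-butyldimethylsilyl)oxy]-1-[4-(methoxymethoxy)phenyl]-7-phenyl-3-[(trimethylsilyl)ethynyl]hept-1-ene
Product: 15 (1E,3R,5S)-5-[(tert-butyldimethylsilyl)oxy]-3-ethynyl-1-[4-(methoxymethoxy)phenyl]-7-phenylhept-1-ene
Conditions: K2CO3 (0.3 equiv), MeOH, 0 °C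
Reagents that add atoms: none
Why: Base-catalysed protodesilylation of the alkynylsilane frees the terminal alkyne while the silyl ether and the acetal stay, and low temperature with substoichiometric carbonate should avoid prototropic shift of the skipped enyne.

Step 12
Reactants: 15 (1E,3R,5S)-5-[(tert-butyldimethylsilyl)oxy]-3-ethynyl-1-[4-(methoxymethoxy)phenyl]-7-phenylhept-1-ene
Product: 18 (1E,3R,5S)-5-[(tert-butyldimethylsilyl)oxy]-1-[4-(methoxymethoxy)phenyl]-7-phenyl-3-{[(triisopropylsilyl)oxy]ethynyl}hept-1-ene, via lithium acetylide 16 (not isolated), via lithium ynolate 17 (not isolated)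
Conditions: LiN(SiMe3)2 (2.2 equiv), t-BuOOH (1.1 equiv, in decane), THF, −78 → 0 °C; then i-Pr3SiOTf (1.2 equiv), −78 °C
Reagents that add atoms: tert-butyl hydroperoxide, CC(C)(C)OO; triisopropylsilyl trifluoromethanesulfonate, CC(C)[Si](OS(=O)(=O)C(F)(F)F)(C(C)C)C(C)C
Why: Electrophilic oxygenation of the lithium acetylide by lithium tert-butyl peroxide gives the lithium ynolate, which the bulky silyl triflate traps on oxygen, and the amide base is too weak to remove the C3 proton.

Step 13
Reactants: 19 3-ethoxycyclobut-2-en-1-one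
Product: 20 3-methoxycyclobut-2-en-1-one
Conditions: MeOH (solvent), (±)-camphorsulfonic acid (2 mol%), rt; NaHCO3, distillation
Reagents that add atoms: methanol, CO
Why: Acid-catalysed transetherification of a vinylogous ester (addition of methanol at C3 of the protonated enone, loss of ethanol) is driven to the methyl ether by methanol as solvent.

Step 14
Reactants: 18 (1E,3R,5S)-5-[(tert-butyldimethylsilyl)oxy]-1-[4-(methoxymethoxy)phenyl]-7-phenyl-3-{[(triisopropylsilyl)oxy]ethynyl}hept-1-ene, 20 3-methoxycyclobut-2-en-1-one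
Product: 25 2-R*-5-methoxy-3-[(triisopropylsilyl)oxy]phenol, via (1-methoxyethenyl)ketene 21 (not isolated), via vinylcyclobutenone 22 (not isolated), via dienylketene 23 (not isolated), via cyclohexadienone 24 (not isolated)
Conditions: 20 (1.2 equiv), toluene, 90 °C, sealed tube
Reagents that add atoms: none
Why: Thermal 4π electrocyclic opening of 20 gives (1-methoxyethenyl)ketene 21, whose electrophilic carbonyl carbon is attacked by the oxygen-remote, C3-bearing carbon of the electron-rich siloxyalkyne in a [2+2] cycloaddition to give cyclobutenone 22; a second 4π opening gives dienylketene 23, 6π electrocyclization gives dienone 24, and enolization delivers phenol 25. The closest known reaction type is the Danheiser benzannulation of cyclobutenones with trialkylsiloxyalkynes to resorcinol monosilyl ethers, which tolerates alkynes branched at the propargylic carbon; the 3-alkoxy substituent on the cyclobutenone is the less tested element. Ring A is closed at C1'–C2' by a thermal disrotatory 6π electrocyclization of the dienylketene in which ketene and methoxyvinyl groups are cis, followed by tautomerization, not by ionic substitution. No stereocentre is created: C3 and C5 are carried unchanged, because no acid, base or cation acts at the propargylic position that becomes benzylic. The selectivity needed is regiochemical (C3' between the two oxygens, OMe para) and is secured by the polarity match between the ketene carbonyl carbon and the nucleophilic β-carbon of the ynol ether, while the far higher nucleophilicity of the siloxyalkyne keeps the styrene out of the cycloaddition.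

Step 15
Reactants: 25 2-R*-5-methoxy-3-[(triisopropylsilyl)oxy]phenol
Product: 26 2-R*-5-methoxybenzene-1,3-diol
Conditions: Bu4NF (1.1 equiv), THF, 0 °C
Reagents that add atoms: none
Why: Fluoride should cleave the aryl silyl ether (phenoxide leaving group) much faster than the secondary alkyl silyl ether at 0 °C, giving the resorcinol whose two unsubstituted ring positions are equivalent.

Step 16
Reactants: 26 2-R*-5-methoxybenzene-1,3-diol
Product: 27 2-R*-5-methoxy-1,3-bis(methoxymethoxy)benzene
Conditions: MOMCl (3 equiv), i-Pr2NEt (5 equiv), CH2Cl2, 0 °C → rt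
Reagents that add atoms: chloromethyl methyl ether, COCCl
Why: Double O-alkylation of the phenols gives acetals that tolerate and stabilise the later aryllithium (silyl ethers would migrate to carbon) and keeps the ring symmetric.

Step 17
Reactants: 27 2-R*-5-methoxy-1,3-bis(methoxymethoxy)benzene
Product: 28 2-bromo-4-R*-1-methoxy-3,5-bis(methoxymethoxy)benzene
Conditions: NBS (1.0 equiv), CH2Cl2, −78 → −30 °C, dark
Reagents that add atoms: N-bromosuccinimide, O=C1CCC(=O)N1Br
Why: Electrophilic aromatic bromination of the trialkoxybenzene occurs at one of the two equivalent free positions, the ring being far more nucleophilic than the styrene or ring B, and one equivalent at low temperature should stop at the monobromide.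

Step 18
Reactants: 28 2-bromo-4-R*-1-methoxy-3,5-bis(methoxymethoxy)benzene, 29 (2E)-N-methoxy-N-methyl-3-phenylprop-2-enamide
Product: 31 (2E)-1-[3-R*-6-methoxy-2,4-bis(methoxymethoxy)phenyl]-3-phenylprop-2-en-1-one, via aryllithium 30 (not isolated)
Conditions: n-BuLi (1.05 equiv), THF, −78 °C; then 29 (1.3 equiv), −78 → −20 °C; aq. NH4Cl
Reagents that add atoms: none
Why: Bromine–lithium exchange at −78 °C should outrun deprotonation at C3, and the oxygen-flanked aryllithium adds 1,2 to the Weinreb amide to give a chelated adduct that releases the enone only on work-up (Weinreb ketone synthesis), so over-addition is excluded.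

Step 19
Reactants: 31 (2E)-1-[3-R*-6-methoxy-2,4-bis(methoxymethoxy)phenyl]-3-phenylprop-2-en-1-one
Product: 32 alpinnanin C, (2E)-1-{2,4-dihydroxy-3-[(1E,3R,5S)-5-hydroxy-1-(4-hydroxyphenyl)-7-phenylhept-1-en-3-yl]-6-methoxyphenyl}-3-phenylprop-2-en-1-one
Conditions: aq. HCl (3 M), MeOH, rt
Reagents that add atoms: none
Why: Acid-catalysed acetal exchange of the three aryl methoxymethyl ethers and methanolysis of the silyl ether free all four hydroxyl groups, and mild acid at ambient temperature is chosen so that the 2'-hydroxychalcone should not close to the flavanone and the C5 hydroxyl should not add to the styrene.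

**Compound list**

1 | ethyl 3-oxo-5-phenylpentanoate | CCOC(=O)CC(=O)CCc1ccccc1 | starting material
2 | ethyl (3S)-3-hydroxy-5-phenylpentanoate | CCOC(=O)C[C@@H](O)CCc1ccccc1 | intermediate
3 | ethyl (3S)-3-[(tert-butyldimethylsilyl)oxy]-5-phenylpentanoate | CCOC(=O)C[C@@H](O[Si](C)(C)C(C)(C)C)CCc1ccccc1 | intermediate
4 | (3S)-3-[(tert-butyldimethylsilyl)oxy]-5-phenylpentanal | O=CC[C@@H](O[Si](C)(C)C(C)(C)C)CCc1ccccc1 | intermediate
5 | ethyl (2E,5S)-5-[(tert-butyldimethylsilyl)oxy]-7-phenylhept-2-enoate | CCOC(=O)/C=C/C[C@@H](O[Si](C)(C)C(C)(C)C)CCc1ccccc1 | intermediate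
6 | (2E,5S)-5-[(tert-butyldimethylsilyl)oxy]-7-phenylhept-2-en-1-ol | OC/C=C/C[C@@H](O[Si](C)(C)C(C)(C)C)CCc1ccccc1 | intermediate
7 | diethyl (2E,5S)-5-[(tert-butyldimethylsilyl)oxy]-7-phenylhept-2-en-1-yl phosphate | CCOP(=O)(OCC)OC/C=C/C[C@@H](O[Si](C)(C)C(C)(C)C)CCc1ccccc1 | intermediate
8 | ethynyltrimethylsilane | C#C[Si](C)(C)C | starting material
9 | diisobutyl[(trimethylsilyl)ethynyl]aluminium | CC(C)C[Al](CC(C)C)C#C[Si](C)(C)C | intermediate (not isolated)
10 | (3R,5S)-5-[(tert-butyldimethylsilyl)oxy]-7-phenyl-3-[(trimethylsilyl)ethynyl]hept-1-ene | C[Si](C)(C)C#C[C@@H](C=C)C[C@@H](O[Si](C)(C)C(C)(C)C)CCc1ccccc1 | intermediate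
11 | 4-hydroxybenzaldehyde | O=Cc1ccc(O)cc1 | starting material
12 | 4-(methoxymethoxy)benzaldehyde | COCOc1ccc(C=O)cc1 | intermediate
13 | 1-ethenyl-4-(methoxymethoxy)benzene | C=Cc1ccc(OCOC)cc1 | intermediate
14 | (1E,3R,5S)-5-[(tert-butyldimethylsilyl)oxy]-1-[4-(methoxymethoxy)phenyl]-7-phenyl-3-[(trimethylsilyl)ethynyl]hept-1-ene | C[Si](C)(C)C#C[C@@H](/C=C/c1ccc(OCOC)cc1)C[C@@H](O[Si](C)(C)C(C)(C)C)CCc1ccccc1 | intermediate
15 | (1E,3R,5S)-5-[(tert-butyldimethylsilyl)oxy]-3-ethynyl-1-[4-(methoxymethoxy)phenyl]-7-phenylhept-1-ene | C#C[C@@H](/C=C/c1ccc(OCOC)cc1)C[C@@H](O[Si](C)(C)C(C)(C)C)CCc1ccccc1 | intermediate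
16 | lithium acetylide of 15 | [Li]C#C[C@@H](/C=C/c1ccc(OCOC)cc1)C[C@@H](O[Si](C)(C)C(C)(C)C)CCc1ccccc1 | intermediate (not isolated)
17 | lithium ynolate (lithium 2-R*-ethyn-1-olate) | [Li]OC#C[C@@H](/C=C/c1ccc(OCOC)cc1)C[C@@H](O[Si](C)(C)C(C)(C)C)CCc1ccccc1 | intermediate (not isolated)
18 | (1E,3R,5S)-5-[(tert-butyldimethylsilyl)oxy]-1-[4-(methoxymethoxy)phenyl]-7-phenyl-3-{[(triisopropylsilyl)oxy]ethynyl}hept-1-ene | CC(C)[Si](OC#C[C@@H](/C=C/c1ccc(OCOC)cc1)C[C@@H](O[Si](C)(C)C(C)(C)C)CCc1ccccc1)(C(C)C)C(C)C | intermediate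
19 | 3-ethoxycyclobut-2-en-1-one | CCOC1=CC(=O)C1 | starting material
20 | 3-methoxycyclobut-2-en-1-one | COC1=CC(=O)C1 | intermediate
21 | 3-methoxybuta-1,3-dien-1-one, (1-methoxyethenyl)ketene | COC(=C)C=C=O | intermediate (not isolated)
22 | 4-(1-methoxyethenyl)-2-R*-3-[(triisopropylsilyl)oxy]cyclobut-2-en-1-one (both C4 epimers) | COC(=C)C1C(=O)C([C@@H](/C=C/c2ccc(OCOC)cc2)C[C@@H](O[Si](C)(C)C(C)(C)C)CCc2ccccc2)=C1O[Si](C(C)C)(C(C)C)C(C)C | intermediate (not isolated)
23 | (3E)-5-methoxy-2-R*-3-[(triisopropylsilyl)oxy]hexa-1,3,5-trien-1-one (ketene and methoxyvinyl groups cis) | O=C=C([C@@H](/C=C/c1ccc(OCOC)cc1)C[C@@H](O[Si](C)(C)C(C)(C)C)CCc1ccccc1)/C(O[Si](C(C)C)(C(C)C)C(C)C)=C\C(OC)=C | intermediate (not isolated)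
24 | 5-methoxy-2-R*-3-[(triisopropylsilyl)oxy]cyclohexa-2,4-dien-1-one | O=C1CC(OC)=CC(O[Si](C(C)C)(C(C)C)C(C)C)=C1[C@@H](/C=C/c1ccc(OCOC)cc1)C[C@@H](O[Si](C)(C)C(C)(C)C)CCc1ccccc1 | intermediate (not isolated)
25 | 2-R*-5-methoxy-3-[(triisopropylsilyl)oxy]phenol | COc1cc(O)c([C@@H](/C=C/c2ccc(OCOC)cc2)C[C@@H](O[Si](C)(C)C(C)(C)C)CCc2ccccc2)c(O[Si](C(C)C)(C(C)C)C(C)C)c1 | intermediate
26 | 2-R*-5-methoxybenzene-1,3-diol | COc1cc(O)c([C@@H](/C=C/c2ccc(OCOC)cc2)C[C@@H](O[Si](C)(C)C(C)(C)C)CCc2ccccc2)c(O)c1 | intermediate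
27 | 2-R*-5-methoxy-1,3-bis(methoxymethoxy)benzene | COc1cc(OCOC)c([C@@H](/C=C/c2ccc(OCOC)cc2)C[C@@H](O[Si](C)(C)C(C)(C)C)CCc2ccccc2)c(OCOC)c1 | intermediate
28 | 2-bromo-4-R*-1-methoxy-3,5-bis(methoxymethoxy)benzene | COc1cc(OCOC)c([C@@H](/C=C/c2ccc(OCOC)cc2)C[C@@H](O[Si](C)(C)C(C)(C)C)CCc2ccccc2)c(OCOC)c1Br | intermediate
29 | (2E)-N-methoxy-N-methyl-3-phenylprop-2-enamide (N-methoxy-N-methylcinnamamide) | CON(C)C(=O)/C=C/c1ccccc1 | starting material
30 | [3-R*-6-methoxy-2,4-bis(methoxymethoxy)phenyl]lithium | COc1cc(OCOC)c([C@@H](/C=C/c2ccc(OCOC)cc2)C[C@@H](O[Si](C)(C)C(C)(C)C)CCc2ccccc2)c(OCOC)c1[Li] | intermediate (not isolated)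
31 | (2E)-1-[3-R*-6-methoxy-2,4-bis(methoxymethoxy)phenyl]-3-phenylprop-2-en-1-one | COc1cc(OCOC)c([C@@H](/C=C/c2ccc(OCOC)cc2)C[C@@H](O[Si](C)(C)C(C)(C)C)CCc2ccccc2)c(OCOC)c1C(=O)/C=C/c1ccccc1 | intermediate
32 | alpinnanin C, (2E)-1-{2,4-dihydroxy-3-[(1E,3R,5S)-5-hydroxy-1-(4-hydroxyphenyl)-7-phenylhept-1-en-3-yl]-6-methoxyphenyl}-3-phenylprop-2-en-1-one | COc1cc(O)c([C@@H](/C=C/c2ccc(O)cc2)C[C@@H](O)CCc2ccccc2)c(O)c1C(=O)/C=C/c1ccccc1 | target

**Step count and risks**

Total: 19 steps. Longest linear sequence: 16 steps (1 → 2 → 3 → 4 → 5 → 6 → 7 → 10 → 14 → 15 → 18 → 25 → 26 → 27 → 28 → 31 → 32). Steps 8–9 and step 13 are side branches.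

Steps most likely to fail:

1. Step 14. The vinylogous-ester cyclobutenone may open too slowly at temperatures the siloxyalkyne survives (silyl shift to a silylketene, hydrolysis), or the vinylketene may be lost by dimerisation or by acylating the product phenol. Fallback: the same vinylketene 21 is generated at ambient temperature by a photochemical Wolff rearrangement instead of a thermal ring opening. Purchased 3,3-dimethoxybutan-2-one loses methanol on heating with catalytic p-TsOH to give 3-methoxybut-3-en-2-one F1. Its lithium enolate (LiN(SiMe3)2, THF, −78 °C) is acylated with 2,2,2-trifluoroethyl trifluoroacetate to 1,1,1-trifluoro-5-methoxyhex-5-ene-2,4-dione F2. Detrifluoroacetylative diazo transfer (MsN3, Et3N, H2O, MeCN) then gives 1-diazo-3-methoxybut-3-en-2-one F3. Irradiation of F3 with siloxyalkyne 18 (λ > 350 nm so that the styrene is not excited, CH2Cl2, rt), followed by warming to 60–80 °C, should run the cascade through 22, 23 and 24. The fallback sets out from 18 and rejoins the route at 25.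

2. Step 7. Facial discrimination at C3 by the catalyst may be insufficient next to the existing C5 centre, or substitution may leak to the linear SN2 product. Fallback: C3 is set by reagent-controlled epoxidation and stereospecific epoxide opening. Allylic alcohol 6 undergoes Sharpless asymmetric epoxidation (Ti(Oi-Pr)4, L-(+)-diethyl tartrate, t-BuOOH, 4 Å molecular sieves, CH2Cl2, −20 °C) to [(2S,3S)-3-{(2S)-2-[(tert-butyldimethylsilyl)oxy]-4-phenylbutyl}oxiran-2-yl]methanol F4. Diethyl[(trimethylsilyl)ethynyl]aluminium F5 (from 8, n-BuLi, then Et2AlCl, toluene) opens the epoxide at C3 with inversion to give (2R,3S,5S)-5-[(tert-butyldimethylsilyl)oxy]-7-phenyl-3-[(trimethylsilyl)ethynyl]heptane-1,2-diol F6. Corey–Winter olefination via (4R)-4-{(3S,5S)-5-[(tert-butyldimethylsilyl)oxy]-7-phenyl-1-(trimethylsilyl)hept-1-yn-3-yl}-1,3-dioxolane-2-thione F7 (1,1'-thiocarbonyldiimidazole; then P(OMe)3, heat) removes the diol as the terminal alkene. The fallback sets out from 6 and rejoins the route at 10.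

3. Step 10. The ruthenium carbene may be diverted into enyne metathesis with, or sequestered by, the trimethylsilylalkyne, and the branched olefin may turn over so slowly that self-metathesis of the styrene takes over. Fallback: the alkyne is carried through the metathesis under a bulkier triisopropylsilyl cap and released afterwards with silver fluoride. Phosphate 7 is treated as in step 7 with diisobutyl[(triisopropylsilyl)ethynyl]aluminium F8 (from purchased ethynyltriisopropylsilane, i-Bu2AlH, Et3N cat.) to give (3R,5S)-5-[(tert-butyldimethylsilyl)oxy]-7-phenyl-3-[(triisopropylsilyl)ethynyl]hept-1-ene F9. Cross-metathesis with 13 as in step 10 gives (1E,3R,5S)-5-[(tert-butyldimethylsilyl)oxy]-1-[4-(methoxymethoxy)phenyl]-7-phenyl-3-[(triisopropylsilyl)ethynyl]hept-1-ene F10. AgF in MeOH followed by dilute HCl frees the alkyne without touching the C5 silyl ether. The fallback sets out from 7 and rejoins the route at 15.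

**Further compounds**

F1 | step 14 | 3-methoxybut-3-en-2-one | C=C(OC)C(C)=O
F2 | step 14 | 1,1,1-trifluoro-5-methoxyhex-5-ene-2,4-dione | C=C(OC)C(=O)CC(=O)C(F)(F)F
F3 | step 14 | 1-diazo-3-methoxybut-3-en-2-one | C=C(OC)C(=O)C=[N+]=[N-]
F4 | step 7 | [(2S,3S)-3-{(2S)-2-[(tert-butyldimethylsilyl)oxy]-4-phenylbutyl}oxiran-2-yl]methanol | OC[C@@H]1O[C@H]1C[C@@H](O[Si](C)(C)C(C)(C)C)CCc1ccccc1
F5 | step 7 | diethyl[(trimethylsilyl)ethynyl]aluminium | CC[Al](CC)C#C[Si](C)(C)C
F6 | step 7 | (2R,3S,5S)-5-[(tert-butyldimethylsilyl)oxy]-7-phenyl-3-[(trimethylsilyl)ethynyl]heptane-1,2-diol | OC[C@H](O)[C@H](C#C[Si](C)(C)C)C[C@@H](O[Si](C)(C)C(C)(C)C)CCc1ccccc1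
F7 | step 7 | (4R)-4-{(3S,5S)-5-[(tert-butyldimethylsilyl)oxy]-7-phenyl-1-(trimethylsilyl)hept-1-yn-3-yl}-1,3-dioxolane-2-thione | S=C1OC[C@H](O1)[C@H](C#C[Si](C)(C)C)C[C@@H](O[Si](C)(C)C(C)(C)C)CCc1ccccc1
F8 | step 10 | diisobutyl[(triisopropylsilyl)ethynyl]aluminium | CC(C)C[Al](CC(C)C)C#C[Si](C(C)C)(C(C)C)C(C)C
F9 | step 10 | (3R,5S)-5-[(tert-butyldimethylsilyl)oxy]-7-phenyl-3-[(triisopropylsilyl)ethynyl]hept-1-ene | CC(C)[Si](C#C[C@@H](C=C)C[C@@H](O[Si](C)(C)C(C)(C)C)CCc1ccccc1)(C(C)C)C(C)C
F10 | step 10 | (1E,3R,5S)-5-[(tert-butyldimethylsilyl)oxy]-1-[4-(methoxymethoxy)phenyl]-7-phenyl-3-[(triisopropylsilyl)ethynyl]hept-1-ene | CC(C)[Si](C#C[C@@H](/C=C/c1ccc(OCOC)cc1)C[C@@H](O[Si](C)(C)C(C)(C)C)CCc1ccccc1)(C(C)C)C(C)C
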